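**Retrosynthetic overview**

1. Target 22 ⇐ hexabenzyl ether 21 by neutral hydrogenolysis, placed last so that C2 cannot epimerise through the chalcone.
2. 21 ⇐ open-chain silyloxy diketo-dioxinone 18: one operation closes ring C through O1–C8a and then builds ring A through C4a–C5. Enabling feature: ring A is a phloroglucinol ring with O1 on C8a, OH on C7 and C5, and the C4 carbonyl on C4a, so it is the folded chain C4–C4a–C8a–C8–C7–C6–C5 of alternating carbonyl carbons, with the C8a ketone five atoms from the C2 hydroxyl.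
3. 18 ⇐ Weinreb amide 13 + keto-dioxinone 16 (Claisen C-acylation); 13 ⇐ boronate 12 + 8-iodoflavone 3 (Suzuki–Miyaura, ring B C6′ to flavone C8).
4. C2 (R) is set on the small fragment by asymmetric transfer hydrogenation of β-keto amide 9 (from aldehyde 5); 3 comes from luteolin by benzylation and C8 iodination.
5. Ring order: the flavone rings (luteolin) and ring B (aldehyde 4) are bought; ring C then ring A are both formed in step 12.

Key step: step 12

Remark 1: C2 of the target is (R) (O1 > aryl > C3 > H); the biaryl axis carries no descriptor and is treated as not configurationally fixed, so rotamers, where visible, are carried as a mixture.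
Remark 2: iodination of per-O-alkylated 5,7-dioxygenated flavones is assumed to occur at C8, as is usual for this class; the site should be confirmed by HMBC before the coupling.
Abbreviations: Bn = benzyl, TES = triethylsilyl, pin = pinacolato, Ar = 4,5-bis(benzyloxy)-2-[5,7-bis(benzyloxy)-2-(3,4-bis(benzyloxy)phenyl)-4-oxo-4H-chromen-8-yl]phenyl.

**Route**

Step 1
Reactants: 1 luteolin
Product: 2 5,7-bis(benzyloxy)-2-[3,4-bis(benzyloxy)phenyl]-4H-chromen-4-one
Conditions: BnBr (6 equiv), K2CO3, DMF, 80 °C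
Reagents that add atoms: benzyl bromide BrCc1ccccc1
Why: Williamson etherification of all four phenols; the hydrogen-bonded 5-OH needs excess reagent and heat.

Step 2
Reactants: 2 tetra-O-benzylluteolin
Product: 3 5,7-bis(benzyloxy)-2-[3,4-bis(benzyloxy)phenyl]-8-iodo-4H-chromen-4-one
Conditions: NIS, CF3CO2H (cat.), MeCN–CH2Cl2, 0 °C to rt
Reagents that add atoms: N-iodosuccinimide O=C1CCC(=O)N1I
Why: electrophilic aromatic iodination at C8 of the most electron-rich ring (between O1 and the 7-benzyloxy group), the usual site for fully O-alkylated 5,7-dioxygenated flavones, while the dialkoxyphenyl ring is deactivated by the pyranone.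

Step 3
Reactants: 4 3,4-bis(benzyloxy)benzaldehyde
Product: 5 4,5-bis(benzyloxy)-2-bromobenzaldehyde
Conditions: Br2, NaOAc, AcOH, rt
Reagents that add atoms: bromine BrBr
Why: electrophilic bromination para to the 3-benzyloxy group and ortho to the formyl group, the known outcome for 3,4-dialkoxybenzaldehydes; NaOAc buffers HBr so the benzyl ethers survive.

Step 4
Reactants: 5 4,5-bis(benzyloxy)-2-bromobenzaldehyde; 6 N-methoxy-N-methylacetamide
Product: 8 rac-3-[4,5-bis(benzyloxy)-2-bromophenyl]-3-hydroxy-N-methoxy-N-methylpropanamide, via lithium enolate 7 (not isolated)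
Conditions: 6, LiN(iPr)2, THF, −78 °C; then 5; aq. NH4Cl
Reagents that add atoms: none
Why: aldol addition of the amide lithium enolate to the aldehyde; the product is racemic on purpose because the configuration is set in step 6.

Step 5
Reactants: 8 racemic β-hydroxy Weinreb amide
Product: 9 3-[4,5-bis(benzyloxy)-2-bromophenyl]-N-methoxy-N-methyl-3-oxopropanamide
Conditions: IBX (1.3 equiv), DMSO, rt
Reagents that add atoms: none
Why: IBX oxidation of a benzylic secondary alcohol to the ketone, which leaves the amide, aryl bromide and benzyl ethers untouched.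

Step 6
Reactants: 9 β-keto Weinreb amide
Product: 10 (R)-3-[4,5-bis(benzyloxy)-2-bromophenyl]-3-hydroxy-N-methoxy-N-methylpropanamide
Conditions: RuCl(p-cymene)[(R,R)-TsDPEN] (2 mol %), HCO2H–Et3N (5:2), DMF, 40 °C
Reagents that add atoms: none
Why: Noyori–Ikariya asymmetric transfer hydrogenation of an aryl ketone; the (R,R)-ligated ruthenium hydride delivers hydrogen through the six-membered outer-sphere transition state with the aryl group in the CH/π position, the sense that gives (R)-1-phenylethanol from acetophenone and therefore the (R)-carbinol here.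

Step 7
Reactants: 10 (R)-β-hydroxy Weinreb amide
Product: 11 (R)-3-[4,5-bis(benzyloxy)-2-bromophenyl]-N-methoxy-N-methyl-3-(triethylsilyloxy)propanamide
Conditions: TESCl, imidazole, DMF, 0 °C to rt
Reagents that add atoms: chlorotriethylsilane CC[Si](Cl)(CC)CC
Why: silylation masks the alcohol through the basic steps 8, 9 and 11 and stays acid-labile enough to be removed inside the key step.

Step 8
Reactants: 11 TES ether
Product: 12 (R)-3-[4,5-bis(benzyloxy)-2-(4,4,5,5-tetramethyl-1,3,2-dioxaborolan-2-yl)phenyl]-N-methoxy-N-methyl-3-(triethylsilyloxy)propanamide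
Conditions: B2pin2, PdCl2(dppf) (5 mol %), KOAc, 1,4-dioxane, 90 °C
Reagents that add atoms: bis(pinacolato)diboron CC1(C)OB(OC1(C)C)B1OC(C)(C)C(C)(C)O1
Why: Miyaura borylation of the aryl bromide; Weinreb amide, silyl ether and benzyl ethers tolerate KOAc and palladium.

Step 9
Reactants: 12 aryl boronate; 3 8-iodoflavone
Product: 13 (R)-3-Ar-N-methoxy-N-methyl-3-(triethylsilyloxy)propanamide
Conditions: Pd(OAc)2 (5 mol %), SPhos (10 mol %), K3PO4, toluene–H2O (10:1), 90 °C
Reagents that add atoms: none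
Why: Suzuki–Miyaura coupling with a dialkylbiarylphosphine ligand suited to tri-ortho-substituted biaryls joins ring B C6′ to flavone C8 before the base-sensitive flavanone exists.

Step 10
Reactants: 14 2,2,6-trimethyl-4H-1,3-dioxin-4-one
Product: 16 2,2-dimethyl-6-(2-oxopropyl)-4H-1,3-dioxin-4-one, via lithium dienolate 15 (not isolated)
Conditions: LiN(SiMe3)2, THF, −78 °C; then AcCl (0.5 equiv), −78 to −20 °C
Reagents that add atoms: acetyl chloride CC(=O)Cl
Why: vinylogous Claisen C-acetylation of the dioxinone dienolate at the γ-methyl carbon, with half an equivalent of acyl chloride because the more acidic product consumes a second equivalent of enolate.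

Step 11
Reactants: 13 biaryl Weinreb amide; 16 keto-dioxinone
Product: 18 6-[(6R)-6-Ar-2,4-dioxo-6-(triethylsilyloxy)hexyl]-2,2-dimethyl-4H-1,3-dioxin-4-one, via dilithium dianion 17 (not isolated)
Conditions: 16 (3 equiv), LiN(iPr)2 (6 equiv), THF, −78 °C; then 13, −78 to −40 °C; aq. NH4Cl
Reagents that add atoms: none
Why: crossed Claisen condensation in which the dianion of the keto-dioxinone reacts at its terminal methyl carbon with the Weinreb amide, a known way to make diketo-dioxinones, the chelated tetrahedral intermediate preventing over-addition.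

Step 12
Reactants: 18 silyloxy diketo-dioxinone
Product: 21 (2R)-2-Ar-5,7-dihydroxychroman-4-one, via dihydropyranone 19 (not isolated), via acylketene 20 (not isolated)
Conditions: CF3CO2H (5 equiv), wet CH2Cl2, 0 °C; toluene chase and evaporation; then toluene (0.005 M), 4 Å molecular sieves, 110 °C, one flask
Reagents that add atoms: none
Why: Proposed new method: wet CF3CO2H at 0 °C removes the TES group and the freed C2 hydroxyl adds to the C8a ketone of the enolised C4/C8a β-diketone and water is lost (6-exo-trig hemiketalisation then dehydration), which forms O1–C8a and closes ring C as dihydropyranone 19, the known acid cyclodehydration of δ-hydroxy or δ-silyloxy β-diketones; at 110 °C the dioxinone then loses acetone by retro-(4+2) cycloreversion to acylketene 20, whose C7 enol form is a dienylketene (C4a=C8a–C8=C7–C6=C5=O) that closes C4a–C5 by 6π electrocyclisation (equally a 6-exo-dig C-acylation of the vinylogous ester carbon C4a) and tautomerises to the 5,7-dihydroxylated benzene ring A. The closest known reaction types are the thermal dioxinone-to-acylketene route to resorcylates and the dienylketene electrocyclisation that ends a Danheiser benzannulation; what has not been shown is capture of such an acylketene by the α-carbon of a dihydropyranone to give a phloroglucinol ring. No stereocentre is formed: O1 is the nucleophile and the C2–O1 bond is never broken, so the (R) configuration set in step 6 is retained. The step needs ring C to close before the ketene appears, and the temperature staging secures this: once O1 sits on C8a there is no C8a enol oxygen left to trap the ketene as a 4-hydroxy-2-pyranone, and C4 is locked in ring C so that the aldol-type (resorcylate) folding of C6 onto C4 is geometrically impossible, which leaves C4a as the only nucleophilic atom placed for a six-membered closure onto C5. High dilution and molecular sieves suppress bimolecular and hydrolytic capture of the ketene, and the short cold acid stage keeps the para-alkoxybenzylic C2–O1 bond from ionising.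

Step 13
Reactants: 21 hexabenzyl ether
Product: 22 (2R)-2-{2-[2-(3,4-dihydroxyphenyl)-5,7-dihydroxy-4-oxo-4H-chromen-8-yl]-4,5-dihydroxyphenyl}-5,7-dihydroxychroman-4-one
Conditions: H2 (1 atm), Pd/C (10 wt %), THF–MeOH, rt
Reagents that add atoms: none
Why: hydrogenolysis of the six benzyl aryl ethers under neutral conditions, which avoids the base-induced ring opening to the chalcone that would racemise C2, while the aryl ketone, the flavone C2=C3 bond and the benzylic C2–O1 bond are reduced far more slowly than O-benzyl groups.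

**Compound list**

1 | luteolin | O=c1cc(-c2ccc(O)c(O)c2)oc2cc(O)cc(O)c12 | starting material
2 | 5,7-bis(benzyloxy)-2-[3,4-bis(benzyloxy)phenyl]-4H-chromen-4-one | O=c1cc(-c2ccc(OCc3ccccc3)c(OCc3ccccc3)c2)oc2cc(OCc3ccccc3)cc(OCc3ccccc3)c12 | intermediate
3 | 5,7-bis(benzyloxy)-2-[3,4-bis(benzyloxy)phenyl]-8-iodo-4H-chromen-4-one | O=c1cc(-c2ccc(OCc3ccccc3)c(OCc3ccccc3)c2)oc2c(I)c(OCc3ccccc3)cc(OCc3ccccc3)c12 | intermediate
4 | 3,4-bis(benzyloxy)benzaldehyde | O=Cc1ccc(OCc2ccccc2)c(OCc2ccccc2)c1 | starting material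
5 | 4,5-bis(benzyloxy)-2-bromobenzaldehyde | O=Cc1cc(OCc2ccccc2)c(OCc2ccccc2)cc1Br | intermediate
6 | N-methoxy-N-methylacetamide | CC(=O)N(C)OC | starting material
7 | lithium enolate of N-methoxy-N-methylacetamide (not isolated) | [Li+].C=C([O-])N(C)OC | intermediate
8 | rac-3-[4,5-bis(benzyloxy)-2-bromophenyl]-3-hydroxy-N-methoxy-N-methylpropanamide | CON(C)C(=O)CC(O)c1cc(OCc2ccccc2)c(OCc2ccccc2)cc1Br | intermediate
9 | 3-[4,5-bis(benzyloxy)-2-bromophenyl]-N-methoxy-N-methyl-3-oxopropanamide | CON(C)C(=O)CC(=O)c1cc(OCc2ccccc2)c(OCc2ccccc2)cc1Br | intermediate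
10 | (R)-3-[4,5-bis(benzyloxy)-2-bromophenyl]-3-hydroxy-N-methoxy-N-methylpropanamide | CON(C)C(=O)C[C@H](c1cc(OCc2ccccc2)c(OCc2ccccc2)cc1Br)O | intermediate
11 | (R)-3-[4,5-bis(benzyloxy)-2-bromophenyl]-N-methoxy-N-methyl-3-(triethylsilyloxy)propanamide | CON(C)C(=O)C[C@H](c1cc(OCc2ccccc2)c(OCc2ccccc2)cc1Br)O[Si](CC)(CC)CC | intermediate
12 | (R)-3-[4,5-bis(benzyloxy)-2-(pinacolboryl)phenyl]-N-methoxy-N-methyl-3-(triethylsilyloxy)propanamide | CON(C)C(=O)C[C@H](c1cc(OCc2ccccc2)c(OCc2ccccc2)cc1B2OC(C)(C)C(C)(C)O2)O[Si](CC)(CC)CC | intermediate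
13 | (R)-3-Ar-N-methoxy-N-methyl-3-(triethylsilyloxy)propanamide | CON(C)C(=O)C[C@H](c1cc(OCc2ccccc2)c(OCc2ccccc2)cc1-c1c(OCc2ccccc2)cc(OCc2ccccc2)c2c(=O)cc(-c3ccc(OCc4ccccc4)c(OCc4ccccc4)c3)oc12)O[Si](CC)(CC)CC | intermediate
14 | 2,2,6-trimethyl-4H-1,3-dioxin-4-one | CC1=CC(=O)OC(C)(C)O1 | starting material
15 | lithium dienolate of 14 (not isolated) | [Li+].C=C1C=C([O-])OC(C)(C)O1 | intermediate
16 | 2,2-dimethyl-6-(2-oxopropyl)-4H-1,3-dioxin-4-one | CC(=O)CC1=CC(=O)OC(C)(C)O1 | intermediate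
17 | dilithium dianion of 16 (not isolated) | [Li+].[Li+].C=C([O-])C=C1C=C([O-])OC(C)(C)O1 | intermediate
18 | 6-[(6R)-6-Ar-2,4-dioxo-6-(triethylsilyloxy)hexyl]-2,2-dimethyl-4H-1,3-dioxin-4-one | CC1(C)OC(=O)C=C(CC(=O)CC(=O)C[C@H](c2cc(OCc3ccccc3)c(OCc3ccccc3)cc2-c2c(OCc3ccccc3)cc(OCc3ccccc3)c3c(=O)cc(-c4ccc(OCc5ccccc5)c(OCc5ccccc5)c4)oc23)O[Si](CC)(CC)CC)O1 | intermediate
19 | (2R)-2-Ar-6-[(2,2-dimethyl-4-oxo-4H-1,3-dioxin-6-yl)methyl]-2,3-dihydro-4H-pyran-4-one (not isolated) | O=C1C[C@H](c2cc(OCc3ccccc3)c(OCc3ccccc3)cc2-c2c(OCc3ccccc3)cc(OCc3ccccc3)c3c(=O)cc(-c4ccc(OCc5ccccc5)c(OCc5ccccc5)c4)oc23)OC(CC2=CC(=O)OC(C)(C)O2)=C1 | intermediate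
20 | (2R)-2-Ar-6-(2,4-dioxobut-3-en-1-yl)-2,3-dihydro-4H-pyran-4-one, acylketene (not isolated) | O=C=CC(=O)CC1=CC(=O)C[C@H](c2cc(OCc3ccccc3)c(OCc3ccccc3)cc2-c2c(OCc3ccccc3)cc(OCc3ccccc3)c3c(=O)cc(-c4ccc(OCc5ccccc5)c(OCc5ccccc5)c4)oc23)O1 | intermediate
21 | (2R)-2-Ar-5,7-dihydroxychroman-4-one | O=C1C[C@H](c2cc(OCc3ccccc3)c(OCc3ccccc3)cc2-c2c(OCc3ccccc3)cc(OCc3ccccc3)c3c(=O)cc(-c4ccc(OCc5ccccc5)c(OCc5ccccc5)c4)oc23)Oc2cc(O)cc(O)c21 | intermediate
22 | (2R)-2-{2-[2-(3,4-dihydroxyphenyl)-5,7-dihydroxy-4-oxo-4H-chromen-8-yl]-4,5-dihydroxyphenyl}-5,7-dihydroxychroman-4-one | O=C1C[C@H](c2cc(O)c(O)cc2-c2c(O)cc(O)c3c(=O)cc(-c4ccc(O)c(O)c4)oc23)Oc2cc(O)cc(O)c21 | target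

**Step count**

Total steps: 13. Longest linear sequence: 10 (steps 3 to 9, then 11, 12 and 13).

**Steps most likely to fail**

Step 12 (proposed new method). The acylketene may be captured by a second molecule, by residual water or silanol, or by an oxygen atom instead of by C4a. The acid stage may also ionise the benzylic C2–O bond before ring C has closed and so erode the enantiomeric purity. The fallback sets out from 13 and comes back to the route at 22; it brings ring A in ready-made and closes the same O1–C8a bond by known chemistry. 5-Fluorobenzene-1,3-diol is benzylated (BnBr, K2CO3, DMF) to 1,3-bis(benzyloxy)-5-fluorobenzene F1 and brominated (NBS, MeCN, para to one benzyloxy group and ortho to fluorine) to 1,5-bis(benzyloxy)-2-bromo-3-fluorobenzene F2. Bromine–lithium exchange (n-BuLi, THF, −78 °C) gives 2,4-bis(benzyloxy)-6-fluorophenyllithium F3, which adds to Weinreb amide 13 to give (R)-1-[2,4-bis(benzyloxy)-6-fluorophenyl]-3-Ar-3-(triethylsilyloxy)propan-1-one F4. HF·pyridine frees (R)-1-[2,4-bis(benzyloxy)-6-fluorophenyl]-3-Ar-3-hydroxypropan-1-one F5. NaH in THF–DMF at 0 °C closes O1–C8a by intramolecular SNAr on the fluorine-bearing carbon activated by the ortho C4 carbonyl, giving (2R)-5,7-bis(benzyloxy)-2-Ar-chroman-4-one F6. Hydrogenolysis as in step 13 then gives 22.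

Step 11. The basic dianion may deprotonate the Weinreb amide at C3, followed by β-elimination of the silanolate, or proton transfer may quench the dianion before C–C bond formation. The fallback sets out from 13 and comes back at 18; it replaces the acylation by an aldol addition and oxidation. Reduction of 13 with iBu2AlH (THF, −78 °C) gives (R)-3-Ar-3-(triethylsilyloxy)propanal F7. Addition of dianion 17, fast at −78 °C at an aldehyde, gives 6-[(6R)-6-Ar-4-hydroxy-2-oxo-6-(triethylsilyloxy)hexyl]-2,2-dimethyl-4H-1,3-dioxin-4-one F8 as a mixture of carbinol epimers. Dess–Martin oxidation of F8 gives 18.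

Step 9. Transmetalation at the hindered boronate may be slow, so that protodeboronation of 12 or hydrodeiodination of 3 outruns the coupling. The fallback sets out from 5 and 3 and comes back at 13; it moves the coupling to the aldehyde stage, where the ortho group is a small formyl, and builds the side chain afterwards. Miyaura borylation of 5 gives 4,5-bis(benzyloxy)-2-(pinacolboryl)benzaldehyde F9, and Suzuki–Miyaura coupling with 3 gives the biaryl aldehyde Ar–CHO F10. The chain is then built as in steps 4 to 7: aldol addition of enolate 7 gives rac-3-Ar-3-hydroxy-N-methoxy-N-methylpropanamide F11, IBX oxidation gives 3-Ar-N-methoxy-N-methyl-3-oxopropanamide F12, transfer hydrogenation with the (R,R) catalyst gives (R)-3-Ar-3-hydroxy-N-methoxy-N-methylpropanamide F13, and silylation with TESCl gives 13.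

**Further compounds**

F1 | step 12 | 1,3-bis(benzyloxy)-5-fluorobenzene | Fc1cc(OCc2ccccc2)cc(OCc2ccccc2)c1
F2 | step 12 | 1,5-bis(benzyloxy)-2-bromo-3-fluorobenzene | Fc1cc(OCc2ccccc2)cc(OCc2ccccc2)c1Br
F3 | step 12 | 2,4-bis(benzyloxy)-6-fluorophenyllithium | [Li]c1c(F)cc(OCc2ccccc2)cc1OCc1ccccc1
F4 | step 12 | (R)-1-[2,4-bis(benzyloxy)-6-fluorophenyl]-3-Ar-3-(triethylsilyloxy)propan-1-one | O=C(C[C@H](c1cc(OCc2ccccc2)c(OCc2ccccc2)cc1-c1c(OCc2ccccc2)cc(OCc2ccccc2)c2c(=O)cc(-c3ccc(OCc4ccccc4)c(OCc4ccccc4)c3)oc12)O[Si](CC)(CC)CC)c1c(F)cc(OCc2ccccc2)cc1OCc1ccccc1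
F5 | step 12 | (R)-1-[2,4-bis(benzyloxy)-6-fluorophenyl]-3-Ar-3-hydroxypropan-1-one | O=C(C[C@H](c1cc(OCc2ccccc2)c(OCc2ccccc2)cc1-c1c(OCc2ccccc2)cc(OCc2ccccc2)c2c(=O)cc(-c3ccc(OCc4ccccc4)c(OCc4ccccc4)c3)oc12)O)c1c(F)cc(OCc2ccccc2)cc1OCc1ccccc1
F6 | step 12 | (2R)-5,7-bis(benzyloxy)-2-Ar-chroman-4-one | O=C1C[C@H](c2cc(OCc3ccccc3)c(OCc3ccccc3)cc2-c2c(OCc3ccccc3)cc(OCc3ccccc3)c3c(=O)cc(-c4ccc(OCc5ccccc5)c(OCc5ccccc5)c4)oc23)Oc2cc(OCc3ccccc3)cc(OCc3ccccc3)c21
F7 | step 11 | (R)-3-Ar-3-(triethylsilyloxy)propanal | O=CC[C@H](c1cc(OCc2ccccc2)c(OCc2ccccc2)cc1-c1c(OCc2ccccc2)cc(OCc2ccccc2)c2c(=O)cc(-c3ccc(OCc4ccccc4)c(OCc4ccccc4)c3)oc12)O[Si](CC)(CC)CC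
F8 | step 11 | 6-[(6R)-6-Ar-4-hydroxy-2-oxo-6-(triethylsilyloxy)hexyl]-2,2-dimethyl-4H-1,3-dioxin-4-one, epimers at the new carbinol | CC1(C)OC(=O)C=C(CC(=O)CC(O)C[C@H](c2cc(OCc3ccccc3)c(OCc3ccccc3)cc2-c2c(OCc3ccccc3)cc(OCc3ccccc3)c3c(=O)cc(-c4ccc(OCc5ccccc5)c(OCc5ccccc5)c4)oc23)O[Si](CC)(CC)CC)O1
F9 | step 9 | 4,5-bis(benzyloxy)-2-(4,4,5,5-tetramethyl-1,3,2-dioxaborolan-2-yl)benzaldehyde | O=Cc1cc(OCc2ccccc2)c(OCc2ccccc2)cc1B2OC(C)(C)C(C)(C)O2
F10 | step 9 | Ar–CHO, 4,5-bis(benzyloxy)-2-[5,7-bis(benzyloxy)-2-(3,4-bis(benzyloxy)phenyl)-4-oxo-4H-chromen-8-yl]benzaldehyde | O=Cc1cc(OCc2ccccc2)c(OCc2ccccc2)cc1-c1c(OCc2ccccc2)cc(OCc2ccccc2)c2c(=O)cc(-c3ccc(OCc4ccccc4)c(OCc4ccccc4)c3)oc12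
F11 | step 9 | rac-3-Ar-3-hydroxy-N-methoxy-N-methylpropanamide | CON(C)C(=O)CC(O)c1cc(OCc2ccccc2)c(OCc2ccccc2)cc1-c1c(OCc2ccccc2)cc(OCc2ccccc2)c2c(=O)cc(-c3ccc(OCc4ccccc4)c(OCc4ccccc4)c3)oc12
F12 | step 9 | 3-Ar-N-methoxy-N-methyl-3-oxopropanamide | CON(C)C(=O)CC(=O)c1cc(OCc2ccccc2)c(OCc2ccccc2)cc1-c1c(OCc2ccccc2)cc(OCc2ccccc2)c2c(=O)cc(-c3ccc(OCc4ccccc4)c(OCc4ccccc4)c3)oc12
F13 | step 9 | (R)-3-Ar-3-hydroxy-N-methoxy-N-methylpropanamide | CON(C)C(=O)C[C@H](c1cc(OCc2ccccc2)c(OCc2ccccc2)cc1-c1c(OCc2ccccc2)cc(OCc2ccccc2)c2c(=O)cc(-c3ccc(OCc4ccccc4)c(OCc4ccccc4)c3)oc12)O
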